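**Retrosynthetic overview**

1. Target triacid ⇐ ring-A/B keto dinitrile (C19 and C20 carried as nitriles, C7 as a silyl ether, C3 as ketone); the end game is C3 reduction, nitrile → aldehyde, desilylation, oxidation.
2. Key disconnection: rings B and A are closed in one anionic relay from a C/D bicyclic bis(unsaturated nitrile) and the enolate of a silyl glycolate; bonds formed are C1–C2, C5–C10 and C3–C4.
3. Enabling feature: the two quaternary carbons of ring A, C4 and C10, each carry a carboxyl carbon (C19, C20; 1,3-diaxial, α face) and C2/C3 carry oxygen. C10 and then C4 can therefore be α-cyano carbanions and C2–C3 an α-silyloxy acetate unit; ring B (C5–C6–C8–C9–C10) closes 5-exo between them.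
4. C/D enone: ring D by Pd enolate alkenylation of a 4,4-disubstituted cyclohexenone (ring C, from 3-ethoxycyclohexenone by Stork–Danheiser transposition); C8 and C6 by Pd- and Ir-catalysed allylic alkylations; C9 by conjugate addition.
5. Ring order: C, then D, then B and A together.

Key step: step 15

Remark (numbering): C-numbers and α/β refer to gibberellane numbering of the target; ring C = C8, C9, C11–C14, ring D = C8, C14, C13, C16, C15.
Remark (assumption): the enantiomer of the phosphoramidite ligand (step 5) and of the PHOX ligand (step 6) is taken to be the one that gives the drawn C6 and C8 configurations; both ligands exist in either enantiomeric form.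

**Route**

Step 1
Reactants: 1 (E)-but-2-ene-1,4-diol; 2 tert-butyl(chloro)diphenylsilane
Product: 3 (E)-4-(tert-butyldiphenylsilyloxy)but-2-en-1-ol
Conditions: NaH (1.0 equiv), THF, 0 °C; then 2, 0 °C → rt
Reagents that add atoms: tert-butyl(chloro)diphenylsilane CC(C)(C)[Si](Cl)(c1ccccc1)c1ccccc1
Why: Monosilylation of a symmetrical diol through its sparingly soluble mono-sodium alkoxide (Williamson-type O-silylation) should stop after one silyl group.

Step 2
Reactants: 3 (E)-4-(tert-butyldiphenylsilyloxy)but-2-en-1-ol; 4 methyl chloroformate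
Product: 5 (E)-4-(tert-butyldiphenylsilyloxy)but-2-enyl methyl carbonate
Conditions: pyridine, CH2Cl2, 0 °C
Reagents that add atoms: methyl chloroformate COC(=O)Cl
Why: O-Acylation of the primary allylic alcohol gives the carbonate leaving group needed for metal–allyl formation.

Step 3
Reactants: 6 2-chloroprop-2-en-1-ol; 7 1,1'-carbonyldiimidazole
Product: 8 2-chloroallyl 1H-imidazole-1-carboxylate
Conditions: THF, 0 °C → rt
Reagents that add atoms: 1,1'-carbonyldiimidazole O=C(n1ccnc1)n1ccnc1
Why: Acyl transfer from the diimidazolide to the alcohol gives a stable alkoxycarbonyl-imidazole C-acylating agent.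

Step 4
Reactants: 9 3-ethoxycyclohex-2-en-1-one; 8 2-chloroallyl 1H-imidazole-1-carboxylate
Product: 10 2-chloroallyl 4-ethoxy-2-oxocyclohex-3-ene-1-carboxylate (racemic)
Conditions: LiN(i-Pr)2 (2.1 equiv), THF, −78 °C; then 8, −78 → −40 °C
Reagents that add atoms: 2-chloroallyl 1H-imidazole-1-carboxylate C=C(Cl)COC(=O)n1ccnc1
Why: Kinetic α′-lithiation of the vinylogous ester and C-acylation (Claisen-type) give the β-keto ester, whose ring carbon is the future C8.

Step 5
Reactants: 10 2-chloroallyl 4-ethoxy-2-oxocyclohex-3-ene-1-carboxylate; 5 (E)-4-(tert-butyldiphenylsilyloxy)but-2-enyl methyl carbonate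
Product: 11 2-chloroallyl 1-[(2S)-1-(tert-butyldiphenylsilyloxy)but-3-en-2-yl]-4-ethoxy-2-oxocyclohex-3-ene-1-carboxylate (one diastereomer expected; the ring quaternary centre is not assigned because step 6 erases it)
Conditions: [Ir(cod)Cl]2 (2 mol%), N-aryl phosphoramidite ligand (Me-THQphos type, 4 mol%), 1,5,7-triazabicyclo[4.4.0]dec-5-ene (10 mol%), LiBr, THF, 25 °C
Reagents that add atoms: (E)-4-(tert-butyldiphenylsilyloxy)but-2-enyl methyl carbonate COC(=O)OC/C=C/CO[Si](c1ccccc1)(c1ccccc1)C(C)(C)C
Why: Iridium-catalysed branched-selective allylic alkylation of a cyclic β-keto ester: the enolate attacks the substituted terminus of the chiral allyl–iridium complex, so the ligand sets C6 (S) and leaves the vinyl group that later becomes C5.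

Step 6
Reactants: 11 Ir-alkylation product
Product: 12 (6S)-6-[(2S)-1-(tert-butyldiphenylsilyloxy)but-3-en-2-yl]-6-(2-chloroallyl)-3-ethoxycyclohex-2-en-1-one
Conditions: Pd2(dba)3 (2.5 mol%), t-Bu-PHOX (6 mol%), toluene, 40 °C
Reagents that add atoms: none
Why: Palladium-catalysed decarboxylative allylic alkylation (Tsuji–Trost type): loss of CO2 regenerates the C8 enolate, which recombines with the 2-chloroallyl–palladium fragment inside the PHOX pocket, so the ligand re-sets the C8 quaternary centre.

Step 7
Reactants: 12 quaternary vinylogous ester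
Product: 13 (4R)-4-[(2S)-1-(tert-butyldiphenylsilyloxy)but-3-en-2-yl]-4-(2-chloroallyl)cyclohex-2-en-1-one
Conditions: i-Bu2AlH, CH2Cl2, −78 °C; then 1 M HCl, THF, 0 °C
Reagents that add atoms: none
Why: Stork–Danheiser transposition: 1,2-reduction of the vinylogous ester and acid-induced loss of ethanol and water give the 4,4-disubstituted enone (ring C) without touching C8 or C6.

Step 8
Reactants: 13 4,4-disubstituted cyclohexenone
Product: 14 C/D enone, 5-[(2S)-1-(tert-butyldiphenylsilyloxy)but-3-en-2-yl]-7-methylenebicyclo[3.2.1]oct-3-en-2-one (C8 and C13 as in the target)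
Conditions: Pd2(dba)3 (5 mol%), XPhos (12 mol%), NaOt-Bu (1.3 equiv), toluene, 80 °C
Reagents that add atoms: none
Why: Palladium-catalysed intramolecular ketone α-alkenylation: the cross-conjugated α′-enolate (the γ-position is quaternary) couples with the alkenyl–palladium chloride, closing ring D 5-exo with the exocyclic methylene in place; C13 is dictated by the bridge.

Step 9
Reactants: 14 C/D enone; 15 diethyl (cyanomethyl)phosphonate
Product: 16 C9 Michael adduct, 4-[cyano(diethoxyphosphoryl)methyl]-substituted bicyclo[3.2.1]octan-2-one (C9 as in the target; both epimers at the phosphonate carbon)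
Conditions: KOt-Bu (0.2 equiv), THF, 0 °C → rt
Reagents that add atoms: diethyl (cyanomethyl)phosphonate CCOP(=O)(CC#N)OCC
Why: Base-catalysed Michael addition of the stabilised carbanion; axial attack on the enone face opposite the two-carbon bridge should set C9 with the new carbon anti to C15, as in the target.

Step 10
Reactants: 16 C9 Michael adduct; 17 4-methylbenzenesulfonohydrazide
Product: 18 C12 tosylhydrazone of 16
Conditions: EtOH, 50 °C
Reagents that add atoms: 4-methylbenzenesulfonohydrazide Cc1ccc(cc1)S(=O)(=O)NN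
Why: Condensation of the only ketone with the sulfonyl hydrazide prepares C12 for deoxygenation.

Step 11
Reactants: 18 C12 tosylhydrazone
Product: 19 C12-deoxy phosphonate nitrile (C9 as in the target; epimers at the phosphonate carbon)
Conditions: catecholborane, CHCl3, 0 °C → rt; then NaOAc·3H2O, reflux
Reagents that add atoms: none
Why: Caglioti-type tosylhydrazone reduction: hydroboration of C=N, then acetate-induced loss of sulfinate and N2 from the diazene gives the C12 methylene without affecting nitrile, phosphonate or alkenes.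

Step 12
Reactants: 19 C12-deoxy phosphonate nitrile; 20 formaldehyde
Product: 21 C/D α-methylene nitrile (2-substituted acrylonitrile on C9, vinyl group on C6)
Conditions: K2CO3, 37% aq. HCHO, THF, rt
Reagents that add atoms: formaldehyde C=O
Why: Horner–Wadsworth–Emmons olefination with formaldehyde converts the phosphonate carbanion into the 1,1-disubstituted acrylonitrile (C10=C1) and removes the stereo-undefined carbon.

Step 13
Reactants: 21 C/D α-methylene nitrile; 22 methacrolein
Product: 23 (E)-enal, C6–CH=C(CH3)–CHO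
Conditions: second-generation Hoveyda–Grubbs catalyst (10 mol%), methacrolein (10 equiv), CH2Cl2, 40 °C
Reagents that add atoms: methacrolein CC(=C)C=O
Why: Olefin cross-metathesis: only the monosubstituted vinyl group is a competent partner (the exocyclic methylene and the acrylonitrile are 1,1-disubstituted), and methacrolein should give the (E)-2-methyl enal.

Step 14
Reactants: 23 (E)-enal; 24 O-(diphenylphosphinyl)hydroxylamine
Product: 25 C/D bis(unsaturated nitrile), with 2-substituted acrylonitrile on C9 and (E)-2-methylalk-2-enenitrile on C6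
Conditions: toluene, 85 °C
Reagents that add atoms: O-(diphenylphosphinyl)hydroxylamine NOP(=O)(c1ccccc1)c1ccccc1
Why: Condensation to the O-phosphinyl oxime and thermal elimination of the phosphinic acid convert the aldehyde into the conjugated nitrile without free ammonia that could add to the acrylonitrile.

Step 15
Reactants: 25 C/D bis(unsaturated nitrile); 26 methyl 2-(tert-butyldimethylsilyloxy)acetate
Product: 30 ring-A/B keto dinitrile (2β-tert-butyldimethylsilyloxy-3-oxo-7-tert-butyldiphenylsilyloxy-gibberell-16-ene-19,20-dinitrile), via lithium enolate 27 (not isolated), via C10 lithionitrile 28 (not isolated), via C4 lithionitrile 29 (not isolated)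
Conditions: 26, LiN(i-Pr)2, THF, −78 °C; then 25, −78 → 0 °C; aq. NH4Cl; then DBU (cat.), CH2Cl2, rt
Reagents that add atoms: methyl 2-(tert-butyldimethylsilyloxy)acetate COC(=O)CO[Si](C)(C)C(C)(C)C
Why: Enolate 27 adds to the unhindered CH2 terminus of the acrylonitrile (C1–C2), the α-cyano carbanion at C10 (28) closes ring B by 5-exo-trig Michael addition to C5 of the tethered unsaturated nitrile, and the new α-cyano carbanion at C4 (29) closes ring A by 6-exo-trig acylation on the glycolate ester (C3–C4), after which methoxide enolises C2–H of the β-keto nitrile and makes the sequence irreversible. The closest known reaction type is the Michael–Michael–Dieckmann (MIMIRC) annulation of an ester enolate with two acrylate units, combined with nitrile-anion cyclisations that forge quaternary carbons. At C10 and then at C4 the slim, rod-like C=C=N–Li unit should take the crowded position between the two branches of the neighbouring stereocentre (C9, then C5) while that centre's hydrogen eclipses the alkyl arm, so the electrophile delivered through the tether leaves the nitriles anti to H9 and H5; this places C20 and C19 on the α face (1,3-diaxial) and C1 and C18 on the β face, and gives the trans A/B fusion (an ester enolate would be expected to give the opposite sense, which is why both carboxyls are carried as nitriles). C5 is set by allylic 1,3-strain at C6 (H6 eclipses the C5=C4 bond, attack syn to C8 and anti to the C7 arm), and C2 equilibrates through its enolate (DBU) to the equatorial 2β-silyl ether, the axial epimer being syn-diaxial to both nitriles. The step needs the first addition to occur only at the acrylonitrile and each carbanion to cyclise faster than it is protonated: the 1,1- versus trisubstituted acceptor pattern secures the first, and the 5-exo and 6-exo geometries, low temperature and the absence of a carbonyl-activated C–H at C6 (C7 is a silyl ether) favour the second.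

Step 16
Reactants: 30 ring-A/B keto dinitrile
Product: 31 3β-alcohol (2β-silyloxy-3β-hydroxy dinitrile)
Conditions: LiBH(s-Bu)3, THF, −78 °C
Reagents that add atoms: none
Why: The bulky borohydride delivers hydride from the equatorial direction and should give the axial 3β-alcohol, cis to the equatorial 2β-silyloxy group (any 2→3 silyl migration is harmless, both ethers are removed in step 18).

Step 17
Reactants: 31 3β-alcohol
Product: 32 19,20-dialdehyde (2β-silyloxy, 3β-hydroxy, 7-silyloxy)
Conditions: i-Bu2AlH (6 equiv), toluene–CH2Cl2, −78 → −20 °C; then aq. potassium sodium tartrate; SiO2/H2O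
Reagents that add atoms: water O
Why: Partial reduction of both tertiary nitriles to N-aluminio imines (the standard route from angular nitriles to aldehydes) and hydrolysis should give the 1,3-diaxial dialdehyde; the C3 aluminium alkoxide is inert.

Step 18
Reactants: 32 19,20-dialdehyde
Product: 33 2β,3β,7-triol 19,20-dialdehyde
Conditions: HF·pyridine, pyridine–THF, 0 °C → rt
Reagents that add atoms: none
Why: Fluoride cleaves both silyl ethers under buffered, non-basic conditions that avoid retro-aldol opening of the β-hydroxy aldehyde.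

Step 19
Reactants: 33 2β,3β,7-triol 19,20-dialdehyde
Product: 35 2β,3β-dihydroxygibberell-16-ene-7,19,20-trioic acid (the target gibberellin), via 7-acid 19,20-dialdehyde 34 (not isolated)
Conditions: TEMPO (cat.), PhI(OAc)2, MeCN–H2O, rt; then NaClO2, NaH2PO4, 2-methyl-2-butene, t-BuOH–H2O, rt
Reagents that add atoms: water O; sodium chlorite [Na+].[O-]Cl=O
Why: The oxoammonium oxidation is selective for the primary C7 alcohol over the secondary cis-diol, and the Pinnick chlorite oxidation then converts the two hindered aldehydes into acids while 2-methyl-2-butene protects the exocyclic alkene.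

**Compound list**

1 | (E)-but-2-ene-1,4-diol | OC/C=C/CO | starting material
2 | tert-butyl(chloro)diphenylsilane | CC(C)(C)[Si](Cl)(c1ccccc1)c1ccccc1 | starting material
3 | (E)-4-(tert-butyldiphenylsilyloxy)but-2-en-1-ol | OC/C=C/CO[Si](c1ccccc1)(c1ccccc1)C(C)(C)C | intermediate
4 | methyl chloroformate | COC(=O)Cl | starting material
5 | (E)-4-(tert-butyldiphenylsilyloxy)but-2-enyl methyl carbonate | COC(=O)OC/C=C/CO[Si](c1ccccc1)(c1ccccc1)C(C)(C)C | intermediate
6 | 2-chloroprop-2-en-1-ol | C=C(Cl)CO | starting material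
7 | 1,1'-carbonyldiimidazole | O=C(n1ccnc1)n1ccnc1 | starting material
8 | 2-chloroallyl 1H-imidazole-1-carboxylate | C=C(Cl)COC(=O)n1ccnc1 | intermediate
9 | 3-ethoxycyclohex-2-en-1-one | CCOC1=CC(=O)CCC1 | starting material
10 | 2-chloroallyl 4-ethoxy-2-oxocyclohex-3-ene-1-carboxylate (racemic) | C=C(Cl)COC(=O)C1CCC(OCC)=CC1=O | intermediate
11 | 2-chloroallyl 1-[(2S)-1-(tert-butyldiphenylsilyloxy)but-3-en-2-yl]-4-ethoxy-2-oxocyclohex-3-ene-1-carboxylate (ring quaternary centre not assigned) | C=C(Cl)COC(=O)C1([C@@H](CO[Si](c2ccccc2)(c2ccccc2)C(C)(C)C)C=C)CCC(OCC)=CC1=O | intermediate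
12 | (6S)-6-[(2S)-1-(tert-butyldiphenylsilyloxy)but-3-en-2-yl]-6-(2-chloroallyl)-3-ethoxycyclohex-2-en-1-one | C=C(Cl)C[C@]1([C@@H](CO[Si](c2ccccc2)(c2ccccc2)C(C)(C)C)C=C)CCC(OCC)=CC1=O | intermediate
13 | (4R)-4-[(2S)-1-(tert-butyldiphenylsilyloxy)but-3-en-2-yl]-4-(2-chloroallyl)cyclohex-2-en-1-one | C=C(Cl)C[C@]1([C@@H](CO[Si](c2ccccc2)(c2ccccc2)C(C)(C)C)C=C)CCC(=O)C=C1 | intermediate
14 | C/D enone, 5-[(2S)-1-(tert-butyldiphenylsilyloxy)but-3-en-2-yl]-7-methylenebicyclo[3.2.1]oct-3-en-2-one | C=C1C[C@]2([C@@H](CO[Si](c3ccccc3)(c3ccccc3)C(C)(C)C)C=C)C[C@H]1C(=O)C=C2 | intermediate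
15 | diethyl (cyanomethyl)phosphonate | CCOP(=O)(CC#N)OCC | starting material
16 | C9 Michael adduct (C12 ketone, cyano phosphonate on C9; phosphonate carbon unassigned) | C=C1C[C@]2([C@@H](CO[Si](c3ccccc3)(c3ccccc3)C(C)(C)C)C=C)C[C@H]1C(=O)C[C@H]2C(C#N)P(=O)(OCC)OCC | intermediate
17 | 4-methylbenzenesulfonohydrazide | Cc1ccc(cc1)S(=O)(=O)NN | starting material
18 | C12 tosylhydrazone of 16 | C=C1C[C@]2([C@@H](CO[Si](c3ccccc3)(c3ccccc3)C(C)(C)C)C=C)C[C@H]1C(=NNS(=O)(=O)c1ccc(C)cc1)C[C@H]2C(C#N)P(=O)(OCC)OCC | intermediate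
19 | C12-deoxy phosphonate nitrile | C=C1C[C@]2([C@@H](CO[Si](c3ccccc3)(c3ccccc3)C(C)(C)C)C=C)C[C@H]1CC[C@H]2C(C#N)P(=O)(OCC)OCC | intermediate
20 | formaldehyde | C=O | starting material
21 | C/D α-methylene nitrile (acrylonitrile on C9, vinyl on C6) | C=C1C[C@]2([C@@H](CO[Si](c3ccccc3)(c3ccccc3)C(C)(C)C)C=C)C[C@H]1CC[C@H]2C(=C)C#N | intermediate
22 | methacrolein | CC(=C)C=O | starting material
23 | (E)-enal | C=C1C[C@]2([C@@H](CO[Si](c3ccccc3)(c3ccccc3)C(C)(C)C)/C=C(\C)C=O)C[C@H]1CC[C@H]2C(=C)C#N | intermediate
24 | O-(diphenylphosphinyl)hydroxylamine | NOP(=O)(c1ccccc1)c1ccccc1 | starting material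
25 | C/D bis(unsaturated nitrile), key-step precursor | C=C1C[C@]2([C@@H](CO[Si](c3ccccc3)(c3ccccc3)C(C)(C)C)/C=C(\C)C#N)C[C@H]1CC[C@H]2C(=C)C#N | intermediate
26 | methyl 2-(tert-butyldimethylsilyloxy)acetate | COC(=O)CO[Si](C)(C)C(C)(C)C | starting material
27 | lithium enolate of 26 | COC(O[Li])=CO[Si](C)(C)C(C)(C)C | intermediate
28 | C10 lithionitrile (after the C1–C2 Michael addition) | C=C1C[C@]2([C@@H](CO[Si](c3ccccc3)(c3ccccc3)C(C)(C)C)/C=C(\C)C#N)C[C@H]1CC[C@H]2C([Li])(C#N)CC(O[Si](C)(C)C(C)(C)C)C(=O)OC | intermediate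
29 | C4 lithionitrile (ring B closed) | C=C1C[C@]23C[C@H]1CC[C@H]2[C@](C#N)(CC(O[Si](C)(C)C(C)(C)C)C(=O)OC)[C@@H](C([Li])(C)C#N)[C@@H]3CO[Si](c1ccccc1)(c1ccccc1)C(C)(C)C | intermediate
30 | ring-A/B keto dinitrile (2β-OTBS, 3-oxo, 7-OTBDPS, 19,20-dinitrile) | C=C1C[C@]23C[C@H]1CC[C@H]2[C@]1(C#N)C[C@H](O[Si](C)(C)C(C)(C)C)C(=O)[C@@](C)(C#N)[C@H]1[C@@H]3CO[Si](c1ccccc1)(c1ccccc1)C(C)(C)C | intermediate
31 | 3β-alcohol dinitrile | C=C1C[C@]23C[C@H]1CC[C@H]2[C@]1(C#N)C[C@H](O[Si](C)(C)C(C)(C)C)[C@H](O)[C@@](C)(C#N)[C@H]1[C@@H]3CO[Si](c1ccccc1)(c1ccccc1)C(C)(C)C | intermediate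
32 | 19,20-dialdehyde (2β-OTBS, 3β-OH, 7-OTBDPS) | C=C1C[C@]23C[C@H]1CC[C@H]2[C@]1(C=O)C[C@H](O[Si](C)(C)C(C)(C)C)[C@H](O)[C@@](C)(C=O)[C@H]1[C@@H]3CO[Si](c1ccccc1)(c1ccccc1)C(C)(C)C | intermediate
33 | 2β,3β,7-triol 19,20-dialdehyde | C=C1C[C@]23C[C@H]1CC[C@H]2[C@]1(C=O)C[C@H](O)[C@H](O)[C@@](C)(C=O)[C@H]1[C@@H]3CO | intermediate
34 | 7-acid 19,20-dialdehyde | C=C1C[C@]23C[C@H]1CC[C@H]2[C@]1(C=O)C[C@H](O)[C@H](O)[C@@](C)(C=O)[C@H]1[C@@H]3C(=O)O | intermediate
35 | 2β,3β-dihydroxygibberell-16-ene-7,19,20-trioic acid (the target gibberellin) | C=C1C[C@]23C[C@H]1CC[C@H]2[C@]1(C(=O)O)C[C@H](O)[C@H](O)[C@@](C)(C(=O)O)[C@H]1[C@@H]3C(=O)O | target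

**Step count and risks**

Total step count: 19. Longest linear sequence: 17 steps (steps 3–19 from 2-chloroprop-2-en-1-ol, and equally steps 1, 2 and 5–19 from (E)-but-2-ene-1,4-diol); the chain from 3-ethoxycyclohex-2-en-1-one (steps 4–19) is one step shorter.

Steps most likely to fail:

1. Step 15. The anion relay may be interrupted by proton transfer from the ester α-C–H at C2 or the allylic C6–H to the α-cyano carbanions, or the 5-exo closure may show poor facial selectivity. Fallback: the three bond formations are run as separate, thermodynamically driven operations. Setting out from 25, the Michael addition of the enolate of 26 at −78 °C is quenched at once with acetic acid to give the open-chain Michael adduct F1. KOt-Bu (cat.) in t-BuOH–THF then equilibrates all carbanions, so that the minor C10 nitrile anion cyclises irreversibly (5-exo Michael, protonation by solvent) to the ring-B dinitrile ester F2, whose diastereomers can be separated. KOt-Bu (1.1 equiv) in THF finally effects the nitrile-anion acylation (Thorpe/Dieckmann type, driven by enolisation at C2), and the route is rejoined at 30.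

2. Step 8. The alkenyl–palladium intermediate may insert into the C6 vinyl group (Heck pathway) instead of coupling with the enolate, oxidative addition into the alkenyl chloride may be slow, or the enolate may self-condense. Fallback: ring D is closed by alkyne activation without a free enolate. Setting out from 12, dehydrochlorination (LiN(i-Pr)2 in excess, THF, −78 → 0 °C) gives the propargyl vinylogous ester F3. Stork–Danheiser transposition (i-Bu2AlH; then 1 M HCl) gives the propargyl enone F4. Soft enolisation (TBSOTf, Et3N, CH2Cl2) gives the cross-conjugated silyl dienol ether F5. Carbocyclisation catalysed by monovalent gold (Ph3PAuCl/AgBF4, CH2Cl2–MeOH, 5-exo-dig, Conia-ene type) then gives the exocyclic methylene, and the route is rejoined at 14.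

3. Step 17. Reduction of the two hindered, mutually 1,3-diaxial nitriles may stop at one nitrile or over-reduce, a formed imine may condense with the neighbouring nitrile, or the β-alkoxy imine may fragment by a retro-aldol pathway. Fallback: the carboxyl level is reached hydrolytically. Setting out from 31, neutral hydration of both nitriles with [PtH{(PMe2O)2H}(PMe2OH)] (EtOH–H2O, 80 °C) gives the bis-carboxamide F6. HF·pyridine gives the triol diamide F7. TEMPO/PhI(OAc)2 in MeCN–H2O gives the 7-acid diamide F8. Nitrosative deamidation of the two primary amides (NaNO2, aq. H2SO4–AcOH, 0 °C) then gives the triacid directly, rejoining the route at 35.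

**Further compounds**

F1 | step 15 | open-chain Michael adduct (C10–H nitrile, glycolate ester) | C=C1C[C@]2([C@@H](CO[Si](c3ccccc3)(c3ccccc3)C(C)(C)C)/C=C(\C)C#N)C[C@H]1CC[C@H]2C(C#N)CC(O[Si](C)(C)C(C)(C)C)C(=O)OC
F2 | step 15 | ring-B dinitrile ester (C4–H nitrile) | C=C1C[C@]23C[C@H]1CC[C@H]2[C@](C#N)(CC(O[Si](C)(C)C(C)(C)C)C(=O)OC)[C@@H](C(C)C#N)[C@@H]3CO[Si](c1ccccc1)(c1ccccc1)C(C)(C)C
F3 | step 8 | propargyl vinylogous ester | C#CC[C@]1([C@@H](CO[Si](c2ccccc2)(c2ccccc2)C(C)(C)C)C=C)CCC(OCC)=CC1=O
F4 | step 8 | propargyl enone | C#CC[C@]1([C@@H](CO[Si](c2ccccc2)(c2ccccc2)C(C)(C)C)C=C)CCC(=O)C=C1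
F5 | step 8 | cross-conjugated silyl dienol ether | C#CC[C@]1([C@@H](CO[Si](c2ccccc2)(c2ccccc2)C(C)(C)C)C=C)CC=C(O[Si](C)(C)C(C)(C)C)C=C1
F6 | step 17 | bis-carboxamide (2β-OTBS, 3β-OH, 7-OTBDPS) | C=C1C[C@]23C[C@H]1CC[C@H]2[C@]1(C(N)=O)C[C@H](O[Si](C)(C)C(C)(C)C)[C@H](O)[C@@](C)(C(N)=O)[C@H]1[C@@H]3CO[Si](c1ccccc1)(c1ccccc1)C(C)(C)C
F7 | step 17 | triol diamide | C=C1C[C@]23C[C@H]1CC[C@H]2[C@]1(C(N)=O)C[C@H](O)[C@H](O)[C@@](C)(C(N)=O)[C@H]1[C@@H]3CO
F8 | step 17 | 7-acid diamide | C=C1C[C@]23C[C@H]1CC[C@H]2[C@]1(C(N)=O)C[C@H](O)[C@H](O)[C@@](C)(C(N)=O)[C@H]1[C@@H]3C(=O)O
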